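# Pollenitin 8-acetate (15): ring A built last by cyclobutenone ring expansion

## The problem

Pollenitin 8-acetate (15) is a flavonol: benzo ring A is fused to the 4-pyranone ring C, which carries the 4-hydroxyphenyl ring B at C2. It has no stereocentre, so the whole task is one of constitution.

Five oxygen substituents occur in three states: free OH at C3, C5 and C4', a methyl ether at C7, and an acetate at C8. The acetate sits on the most crowded oxygen, between C7–OMe and O1, while more accessible or more acidic hydroxyls stay free. Direct acetylation of the parent tetraol therefore cannot be selective.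

Ring A is pentasubstituted: oxygen at C5, C7, C8 and C8a, carbon at C4a, hydrogen only at C6. Simple 1,3,5-trioxygenated building blocks lack the C8 oxygen. The 5,7,8 pattern can also leak into the 5,6,7 pattern by Wessely–Moser ring opening and reclosure in hot acid.

The aryl acetate does not survive alkali, alkaline peroxide, amines, hydrides or strong Lewis acids, which covers most classical flavonol-forming conditions. It must come last or travel only through neutral steps.

The enabling feature lies in ring A:
- O5 and O8 stand para, so ring A is a hydroquinone monoacetate.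
- The C8 acetate is flanked by C7–OMe, and the free C5–OH by C6–H.
- The remaining two atoms, C8a and C4a, are the C6=C5 double bond of a monocyclic 4-pyranone. Its C6 (the future C8a) lies next to the ring oxygen O1 and can be metalated.

This is, atom for atom, the pattern that a 4-alkenyl-4-acyloxy-3-methoxycyclobut-2-enone delivers on thermal ring expansion. Ring A can therefore be built last, onto a finished B–C unit, with every oxygen already in its final state.

## Retrosynthesis

**15 ⇒ 14.** The two O–CH2Ph bonds at O3 and O4' are cut. The last step must free two hydroxyls beside an aryl acetate. Hydrogenolysis is neutral and non-nucleophilic, whereas silyl, acetal or methyl ethers would need fluoride, acid or Lewis acid. O5 needs no protecting group because it is created free in the key step. The precursor 14 is no simpler in skeleton, but only two protecting groups of one kind are carried. The forward reaction must cleave the benzyl ethers faster than it touches C2=C3.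

**14 ⇒ 13 ⇒ 12 ⇒ 11 (key cut).** The C4a–C5 bond of ring A is cut and C5 is reconnected to C8, which contracts ring A to a cyclobutenone hanging on pyranone C6.
- Against its neighbours: cutting ring C (O1–C2, C2–C3) leaves the whole ring A problem untouched. Cutting C8–O leaves the selective acetylation unsolved.
- This cut removes the pentasubstituted benzene ring, the 5,7,8 versus 5,6,7 question and the O5/O8 differentiation together.
- 11 is an isomer of 14, but it falls apart in one further cut into two small pieces. The fate of each ring A oxygen is stored in its position on a four-membered ring.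
- The forward reaction needs a 4π opening to ketene 12 with the pyranonyl group turned inward, a 6π closure onto pyranone C5 to give 13, and enolization.

**11 ⇒ 10 ⇒ 9 + 3; 9 ⇒ 8.** The C8–C8a bond and the O8–acyl bond are cut.
- The two carbonyl groups of dione 3 differ. One is a vinylogous ester and the other is a true ketone flanked by C–OMe. Attack at the latter places OMe at the future C7; attack at the former would place it at C6.
- Alkoxide 10 is the only oxygen nucleophile in the flask, so its acylation is site-specific by default.
- The precursors are a five-carbon dione 3 and a monocyclic pyranone 8.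
- The forward reaction needs selective metalation of 8 at C6 to give 9, and 1,2-addition rather than conjugate addition.

**3 ⇒ 2 ⇒ 1.** A C–H of 3 is traced back to a C–OMe of the symmetrical squarate 1. Hydride adds to one carbonyl to give 2, and acid-induced transposition then expels methanol. This is preferred to building the four-membered ring by cycloaddition, because 1 already contains all four ring carbons and the methoxy group that ends up at C7. The forward reaction must stop at mono-reduction.

**8 ⇒ 6 + 7; 6 ⇒ 5 ⇒ 4.** The C2–C1' bond between rings C and B is cut. In 4, C2 is the β-carbon of the C3 enol and the one nucleophilic carbon of the ring, so a halogen goes there without a directing device (5). Benzylation gives 6, and cross-coupling with boronic acid 7 installs ring B. A de novo pyranone synthesis would cost more steps than this three-step decoration of a purchasable ring. The forward coupling must be mild toward a base-sensitive vinylogous acyl iodide.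

## Roads not taken

**Alternative 1:** The most obvious cut opens ring C at O1–C2 and C2–C3.
- Forward key step: Claisen–Schmidt condensation of acetophenone A1 with aldehyde A2 to chalcone A3, then Algar–Flynn–Oyamada oxidative cyclization to flavonol A4.
- The plan only moves the difficulty into A1, a hexasubstituted benzene with four differently treated oxygens. No building block supplies it, and it would need a multistep sequence of its own, including a C–H oxidation.
- Chalcones with a 6'-alkoxy group tend to divert toward five-membered ring closure under the alkaline peroxide conditions.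
- Those conditions also exclude the acetate, so a third, orthogonal protecting group is needed on O8.
- A4 would still need four more operations before 15 is reached: protection of O3, release of O8, acetylation and global hydrogenolysis.
- The chosen plan needs no orthogonal group and creates ring A in its final oxygenation state.

**Alternative 2:** The C8–O bond is cut, that is, late C–H oxidation.
- Forward key step: Elbs persulfate oxidation of rhamnocitrin A5, para to its 5-OH, to pollenitin A6, followed by acetylation to 15.
- The step supplies only one oxygen.
- A5 must itself be assembled with a selective 7-O-methylation.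
- The oxidation runs in alkali on a substrate whose 3-enol and 4'-phenol are themselves oxidizable.
- The last step asks for acetylation of the most hindered of four hydroxyls in A6, for which the structure offers no handle. Protecting O3 and O4' first restores selectivity only at the price of a long linear sequence.
- In the chosen plan no reagent ever has to choose between oxygens.

**Alternative 3:** Ring A is cut at C5–C6, C7–C8 and C8–C8a, a carbene complex benzannulation.
- Forward key step: Dötz reaction of the chromium carbene complex A7 with methoxyacetylene A8 and one of its own CO ligands. Acetylation of the newborn C8 phenol would give A9.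
- The logic is related, since the para oxygens are distinguished at birth, but there are four drawbacks.
- The metal must be introduced at pyranone C5, where a carbanion lies β to O1 and can expel it with ring opening.
- The oxygen donor on the β-carbon of the alkenyl carbene disfavours CO insertion and favours five-membered ring products.
- A8 is volatile and strongly polarized, and its orientation would rest on the size of a small group.
- O5 emerges as a methyl ether, so A9 needs a Lewis acid demethylation beside the acetate.
- The cyclobutenone route is metal-free in the key step, uses the readily metalated C6, and delivers OH at C5 and the acyl group at C8 directly.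

Key step: step 6

Remark: 15 is achiral. The stereocentres of 2, 10, 11 and 13 arise racemic and are erased, so their SMILES carry no configuration. Pyranone numbering (O1, C2–C6) is used for 4–12 and flavone numbering for 13–15.

## Steps

Step 1
Reactants: 1 dimethyl squarate (3,4-dimethoxycyclobut-3-ene-1,2-dione)
Product: 3 3-methoxycyclobut-3-ene-1,2-dione (methyl semisquarate), via hydride adduct 2 (not isolated)
Conditions: LiAlH(OtBu)3, THF, −78 to −20 °C; aq. HCl quench; crude 2, conc. HCl (cat.), CH2Cl2, rt
Reagents that add atoms: none
Why: The hindered hydride adds once, 1,2, to a squarate carbonyl; acid then ionizes the carbinol of 2, the hydroxyl is transposed 1,3 and methanol is lost. This is the standard conversion of dialkyl squarates into 3-alkoxy-4-R-cyclobutenediones, here with R = H.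

Step 2
Reactants: 4 pyromeconic acid (3-hydroxy-4H-pyran-4-one)
Product: 5 3-hydroxy-2-iodo-4H-pyran-4-one
Conditions: NIS, MeCN, 0 °C to rt, dark
Reagents that add atoms: N-iodosuccinimide, O=C1CCC(=O)N1I
Why: Electrophilic halogenation of an enolic 3-hydroxy-4-pyranone; C2 is the β-carbon of the C3 enol, the site at which pyromeconic and kojic acids undergo halogenation, aldol and Mannich reactions, whereas C5 and C6 belong to the deactivated enone half.

Step 3
Reactants: 5 3-hydroxy-2-iodo-4H-pyran-4-one
Product: 6 3-(benzyloxy)-2-iodo-4H-pyran-4-one
Conditions: BnBr, K2CO3, DMF, rt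
Reagents that add atoms: benzyl bromide, BrCc1ccccc1
Why: Williamson O-alkylation of the acidic enol, as routinely done on maltol and kojic acid; excess reactive halide at room temperature keeps the enolate from attacking the C2–I position of a second molecule.

Step 4
Reactants: 6 3-(benzyloxy)-2-iodo-4H-pyran-4-one; 7 4-(benzyloxy)phenylboronic acid
Product: 8 3-(benzyloxy)-2-[4-(benzyloxy)phenyl]-4H-pyran-4-one
Conditions: Pd(PPh3)4 (cat.), K3PO4, 1,4-dioxane/H2O, 80 °C
Reagents that add atoms: none
Why: Suzuki–Miyaura coupling; the C2–I bond of a γ-pyrone is a vinylogous acyl iodide and adds readily to zerovalent palladium, as in the known couplings of 2-halochromones to flavones. A mild phosphate base spares the pyranone ring.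

Step 5
Reactants: 8 3-(benzyloxy)-2-[4-(benzyloxy)phenyl]-4H-pyran-4-one; 3 3-methoxycyclobut-3-ene-1,2-dione
Product: 11 1-{5-(benzyloxy)-6-[4-(benzyloxy)phenyl]-4-oxo-4H-pyran-2-yl}-2-methoxy-4-oxocyclobut-2-en-1-yl acetate (racemic), via 6-lithiopyranone 9 (not isolated), via lithium alkoxide 10 (not isolated)
Conditions: LiTMP (from TMP, n-BuLi), THF, −78 °C; cannulated into 3, THF, −78 °C; Ac2O, −78 to 0 °C
Reagents that add atoms: acetic anhydride, CC(=O)OC(C)=O
Why: C6–H of 8 is the vinylic C–H next to the ring oxygen of an electron-poor γ-pyrone, the position at which chromones and 4-pyridones are known to be deprotonated, and the very hindered amide (and its amine) adds neither to the pyranone nor to 3. The hard organolithium 9 adds 1,2 to the carbonyl of 3 flanked by C–OMe, because the other carbonyl is a deactivated vinylogous ester (the established regiochemistry for 3-alkoxycyclobutenediones), which fixes OMe at the future C7 and not C6. Alkoxide 10 is the only oxygen nucleophile present, so the anhydride quench places the acetyl group on the future O8 alone; the new quaternary centre is racemic and vanishes in step 6.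

Step 6
Reactants: 11 1-{5-(benzyloxy)-6-[4-(benzyloxy)phenyl]-4-oxo-4H-pyran-2-yl}-2-methoxy-4-oxocyclobut-2-en-1-yl acetate
Product: 14 8-acetoxy-3-(benzyloxy)-2-[4-(benzyloxy)phenyl]-5-hydroxy-7-methoxy-4H-chromen-4-one, via dienylketene 12 (not isolated), via cyclohexadienone 13 (not isolated)
Conditions: toluene (degassed, high dilution), 110 °C, Ar
Reagents that add atoms: none
Why: Heating cleaves the C(=O)–C(OAc) bond of the cyclobutenone in a conrotatory 4π electrocyclic opening to dienylketene 12; the acetoxy donor should rotate outward and the acceptor-like pyranonyl group inward, so that the ketene and the pyranone C5=C6 bond stand cis on the central double bond, and a wrongly opened isomer can only revert to 11. Ring A is then closed by a 6π electrocyclization that joins the electrophilic ketene carbon to pyranone C5, the nucleophilic β-carbon of the O1–C6=C5 enol ether, to give dienone 13. The C4a–H of 13 lies between two carbonyl groups and enolizes at once, so the only new stereocentre is transient and needs no control, while aromatization and the new O5–H···O=C4 chelate make the sequence irreversible. The closest known reaction type is the Moore ring expansion of 4-alkenyl-, 4-(α-alkoxyalkenyl)- and 4-heteroaryl-4-oxycyclobutenones to hydroquinones, whose O-protected variants deliver mono-protected hydroquinones. The selectivity required is purely constitutional and is stored in 11: the carbinol carbon becomes C8 with its acetate, the C–OMe carbon becomes C7, the CH becomes C6 and the ketone carbon becomes the free C5–OH. High dilution and the absence of nucleophiles protect the ketene, and the chelated 5-OH of the product is a poor ketene trap. No acid or base is present, so acetate cleavage and Wessely–Moser isomerization have no pathway.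

Step 7
Reactants: 14 8-acetoxy-3-(benzyloxy)-2-[4-(benzyloxy)phenyl]-5-hydroxy-7-methoxy-4H-chromen-4-one
Product: 15 pollenitin 8-acetate (8-acetoxy-3,5-dihydroxy-2-(4-hydroxyphenyl)-7-methoxy-4H-chromen-4-one)
Conditions: H2 (1 atm), 10% Pd/C, EtOAc/THF, rt
Reagents that add atoms: none
Why: Catalytic hydrogenolysis of benzyl ethers, the standard neutral unmasking of benzylated flavonols, leaves the conjugated C2=C3 bond and the aryl acetate intact. The aprotic solvent excludes transesterification, and the acetate, flanked by OMe and O1, has no neighbouring hydroxyl to migrate to.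

## Compound list

1 | dimethyl squarate (3,4-dimethoxycyclobut-3-ene-1,2-dione) | COC1=C(OC)C(=O)C1=O | starting material
2 | 4-hydroxy-2,3-dimethoxycyclobut-2-en-1-one (racemic) | COC1=C(OC)C(O)C1=O | intermediate
3 | 3-methoxycyclobut-3-ene-1,2-dione | COC1=CC(=O)C1=O | intermediate
4 | pyromeconic acid (3-hydroxy-4H-pyran-4-one) | Oc1coccc1=O | starting material
5 | 3-hydroxy-2-iodo-4H-pyran-4-one | Oc1c(I)occc1=O | intermediate
6 | 3-(benzyloxy)-2-iodo-4H-pyran-4-one | Ic1occc(=O)c1OCc1ccccc1 | intermediate
7 | 4-(benzyloxy)phenylboronic acid | OB(O)c1ccc(OCc2ccccc2)cc1 | starting material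
8 | 3-(benzyloxy)-2-[4-(benzyloxy)phenyl]-4H-pyran-4-one | O=c1ccoc(-c2ccc(OCc3ccccc3)cc2)c1OCc1ccccc1 | intermediate
9 | 3-(benzyloxy)-2-[4-(benzyloxy)phenyl]-6-lithio-4H-pyran-4-one | [Li]c1cc(=O)c(OCc2ccccc2)c(-c2ccc(OCc3ccccc3)cc2)o1 | intermediate
10 | lithium 1-{5-(benzyloxy)-6-[4-(benzyloxy)phenyl]-4-oxo-4H-pyran-2-yl}-2-methoxy-4-oxocyclobut-2-en-1-olate (racemic) | COC1=CC(=O)C1([O-])c1cc(=O)c(OCc2ccccc2)c(-c2ccc(OCc3ccccc3)cc2)o1.[Li+] | intermediate
11 | 1-{5-(benzyloxy)-6-[4-(benzyloxy)phenyl]-4-oxo-4H-pyran-2-yl}-2-methoxy-4-oxocyclobut-2-en-1-yl acetate (racemic) | COC1=CC(=O)C1(OC(C)=O)c1cc(=O)c(OCc2ccccc2)c(-c2ccc(OCc3ccccc3)cc2)o1 | intermediate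
12 | (3Z)-4-acetoxy-4-{5-(benzyloxy)-6-[4-(benzyloxy)phenyl]-4-oxo-4H-pyran-2-yl}-3-methoxybuta-1,3-dien-1-one | O=C=C/C(OC)=C(OC(C)=O)\c1cc(=O)c(OCc2ccccc2)c(-c2ccc(OCc3ccccc3)cc2)o1 | intermediate
13 | 8-acetoxy-3-(benzyloxy)-2-[4-(benzyloxy)phenyl]-7-methoxy-4aH-chromene-4,5-dione (racemic) | COC1=CC(=O)C2C(=O)C(OCc3ccccc3)=C(c3ccc(OCc4ccccc4)cc3)OC2=C1OC(C)=O | intermediate
14 | 8-acetoxy-3-(benzyloxy)-2-[4-(benzyloxy)phenyl]-5-hydroxy-7-methoxy-4H-chromen-4-one | COc1cc(O)c2c(=O)c(OCc3ccccc3)c(-c3ccc(OCc4ccccc4)cc3)oc2c1OC(C)=O | intermediate
15 | pollenitin 8-acetate | COc1cc(O)c2c(=O)c(O)c(-c3ccc(O)cc3)oc2c1OC(C)=O | target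

## Step count and risks

Total step count: 7. Longest linear sequence: 6 steps (4 → 5 → 6 → 8 → 11 → 14 → 15). Step 1 is a one-step side branch.

**Step 6 (key step).**
- Risk: acetoxy is a weaker donor than hydroxy, so the outward preference in the 4π opening may be eroded. The 6π closure onto the pyranone double bond may be slow enough for the ketene to be consumed by intermolecular trapping or oligomerization, and thermal acyl transfer cannot be excluded.
- Fallback: it sets out from alkoxide 10, which is quenched with aq. NH4Cl instead of the anhydride. This gives the tertiary alcohol 4-{5-(benzyloxy)-6-[4-(benzyloxy)phenyl]-4-oxo-4H-pyran-2-yl}-4-hydroxy-3-methoxycyclobut-2-en-1-one F1.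
- F1 is the parent form of the ring expansion, with the strongest outward-rotating donor. Heated under argon, it should give the hydroquinone 3-(benzyloxy)-2-[4-(benzyloxy)phenyl]-5,8-dihydroxy-7-methoxy-4H-chromen-4-one F2.
- The differentiation of O5 and O8 is then handed to chelation. The 5-OH is locked in a hydrogen bond to C4=O and acylates sluggishly, so one equivalent of Ac2O in pyridine at 0 °C should acetylate O8 only. The route is rejoined at 14.

**Step 5.**
- Risk: competing deprotonation at the benzylic CH2 of the O3 benzyl group or at C5, self-condensation of the lithiated pyranone with unmetalated 8, and conjugate addition or methoxide displacement on 3 in place of 1,2-addition.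
- Fallback: it replaces kinetic deprotonation by halogen–metal exchange and sets out from 8.
- Zincation with TMPZnCl·LiCl in THF at 25 °C gives the 6-(chlorozincio)pyranone F3, and iodinolysis gives 3-(benzyloxy)-2-[4-(benzyloxy)phenyl]-6-iodo-4H-pyran-4-one F4.
- I/Mg exchange with iPrMgCl·LiCl at −78 °C gives the 6-(chloromagnesio)pyranone F5. This adds to 3 to form the chloromagnesium alkoxide F6, and the Ac2O quench comes back to 11.

**Step 1.**
- Risk: over-reduction of the squarate, and loss of the small, hydrolytically labile vinylogous ester during the acid step and isolation.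
- Fallback: it sets out from 2, which is deliberately hydrolysed with warm aq. HCl to semisquaric acid (3-hydroxycyclobut-3-ene-1,2-dione) F7, a robust crystalline acid that can be purified. Re-esterification with HC(OMe)3 in MeOH, the method used for squaric acid itself, returns to 3.

**Step 4.**
- Risk: hydrolytic displacement of the vinylogous acyl iodide, base-induced opening of the pyranone, and protodeboronation of the electron-rich boronic acid.
- Fallback: it reverses the polarity, needs no base, and sets out from 6. Zinc insertion (Zn dust, LiCl, THF, 25 °C) gives [3-(benzyloxy)-4-oxo-4H-pyran-2-yl]zinc iodide F8. Negishi coupling with purchased 1-(benzyloxy)-4-iodobenzene F9 under Pd(PPh3)4 catalysis comes back to 8.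

**Step 7.**
- Risk: saturation of C2=C3 on prolonged exposure, or incomplete cleavage at the hindered O3.
- Fallback: it leaves reduction altogether. 14 is debenzylated by a Lewis acid with a cation scavenger (BCl3, pentamethylbenzene, CH2Cl2, −78 °C). At this temperature the non-chelated 7-OMe and the acetate should persist, and 15 is reached directly.

## Further compounds

F1 | step 6 | 4-{5-(benzyloxy)-6-[4-(benzyloxy)phenyl]-4-oxo-4H-pyran-2-yl}-4-hydroxy-3-methoxycyclobut-2-en-1-one (racemic) | COC1=CC(=O)C1(O)c1cc(=O)c(OCc2ccccc2)c(-c2ccc(OCc3ccccc3)cc2)o1
F2 | step 6 | 3-(benzyloxy)-2-[4-(benzyloxy)phenyl]-5,8-dihydroxy-7-methoxy-4H-chromen-4-one | COc1cc(O)c2c(=O)c(OCc3ccccc3)c(-c3ccc(OCc4ccccc4)cc3)oc2c1O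
F3 | step 5 | {5-(benzyloxy)-6-[4-(benzyloxy)phenyl]-4-oxo-4H-pyran-2-yl}zinc chloride | Cl[Zn]c1cc(=O)c(OCc2ccccc2)c(-c2ccc(OCc3ccccc3)cc2)o1
F4 | step 5 | 3-(benzyloxy)-2-[4-(benzyloxy)phenyl]-6-iodo-4H-pyran-4-one | Ic1cc(=O)c(OCc2ccccc2)c(-c2ccc(OCc3ccccc3)cc2)o1
F5 | step 5 | {5-(benzyloxy)-6-[4-(benzyloxy)phenyl]-4-oxo-4H-pyran-2-yl}magnesium chloride | Cl[Mg]c1cc(=O)c(OCc2ccccc2)c(-c2ccc(OCc3ccccc3)cc2)o1
F6 | step 5 | chloromagnesium 1-{5-(benzyloxy)-6-[4-(benzyloxy)phenyl]-4-oxo-4H-pyran-2-yl}-2-methoxy-4-oxocyclobut-2-en-1-olate (racemic) | COC1=CC(=O)C1(O[Mg]Cl)c1cc(=O)c(OCc2ccccc2)c(-c2ccc(OCc3ccccc3)cc2)o1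
F7 | step 1 | semisquaric acid (3-hydroxycyclobut-3-ene-1,2-dione) | OC1=CC(=O)C1=O
F8 | step 4 | [3-(benzyloxy)-4-oxo-4H-pyran-2-yl]zinc iodide | I[Zn]c1occc(=O)c1OCc1ccccc1
F9 | step 4 | 1-(benzyloxy)-4-iodobenzene | Ic1ccc(OCc2ccccc2)cc1
F0 | step 7 | none | none
A1 | alternative 1 | 1-[6-(benzyloxy)-2-hydroxy-4-methoxy-3-(methoxymethoxy)phenyl]ethan-1-one | CC(=O)c1c(O)c(OCOC)c(OC)cc1OCc1ccccc1
A2 | alternative 1 | 4-(benzyloxy)benzaldehyde | O=Cc1ccc(OCc2ccccc2)cc1
A3 | alternative 1 | (E)-1-[6-(benzyloxy)-2-hydroxy-4-methoxy-3-(methoxymethoxy)phenyl]-3-[4-(benzyloxy)phenyl]prop-2-en-1-one | O=C(/C=C/c1ccc(OCc2ccccc2)cc1)c1c(O)c(OCOC)c(OC)cc1OCc1ccccc1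
A4 | alternative 1 | 5-(benzyloxy)-2-[4-(benzyloxy)phenyl]-3-hydroxy-7-methoxy-8-(methoxymethoxy)-4H-chromen-4-one | COCOc1c(OC)cc(OCc2ccccc2)c2c(=O)c(O)c(-c3ccc(OCc4ccccc4)cc3)oc12
A5 | alternative 2 | rhamnocitrin (3,5-dihydroxy-2-(4-hydroxyphenyl)-7-methoxy-4H-chromen-4-one) | COc1cc(O)c2c(=O)c(O)c(-c3ccc(O)cc3)oc2c1
A6 | alternative 2 | pollenitin (3,5,8-trihydroxy-2-(4-hydroxyphenyl)-7-methoxy-4H-chromen-4-one) | COc1cc(O)c2c(=O)c(O)c(-c3ccc(O)cc3)oc2c1O
A7 | alternative 3 | pentacarbonyl[{5-(benzyloxy)-6-[4-(benzyloxy)phenyl]-4-oxo-4H-pyran-3-yl}(methoxy)methylidene]chromium | COC(=[Cr](=C=O)(=C=O)(=C=O)(=C=O)=C=O)c1coc(-c2ccc(OCc3ccccc3)cc2)c(OCc2ccccc2)c1=O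
A8 | alternative 3 | methoxyacetylene | COC#C
A9 | alternative 3 | 8-acetoxy-3-(benzyloxy)-2-[4-(benzyloxy)phenyl]-5,7-dimethoxy-4H-chromen-4-one | COc1cc(OC)c2c(=O)c(OCc3ccccc3)c(-c3ccc(OCc4ccccc4)cc3)oc2c1OC(C)=O
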